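**Conventions.** Atoms carry the numbering of the target hydrindane in all intermediates: C1 (ethylidene-bearing), C2 (acetoxy), C3, C3a, C4 (methylidene-bearing), C5 (enoyloxy), C6 (hydroxy), C7 (isopropyl), C7a. C8 is the ethylidene CH carbon, C9 its methyl, C10 the methylidene CH2. In the decalin intermediates C8 is a ring atom between C2 and C1 (ring B = C3a–C3–C2–C8–C1–C7a). β is the face of H-3a, α the opposite face. TBS = tert-butyldimethylsilyl; "enoate" = (E)-3-methylpent-2-enoate.

Remark (assumption): C1 of β-diketone 16 is configurationally labile; 16 is written as the more stable 1α-acetyl keto form, although enol forms will be present.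

## Analysis of the target

Target 22 is a sesquiterpenoid diester on a trans-fused hydrindane. Ring A is the cyclohexane C3a–C4–C5–C6–C7–C7a and ring B the cyclopentane C1–C2–C3–C3a–C7a, with an exocyclic methylidene on C4 and a Z-ethylidene on C1. The six stereocentres work out as 2R, 3aR, 5S, 6S, 7S, 7aR: H-3a and H-7a are anti, the isopropyl group on C7 is equatorial, the C6 hydroxyl is axial on the face of H-7a, the C5 acyloxy group is axial on the other face, and the C2 acetoxy group lies on the face of H-3a. Sensitive points are two allylic esters, a β,β-disubstituted enoate that can deconjugate or lose its E geometry, a free hydroxyl next to an ester, and a 1,1-disubstituted alkene. The difficulty is a strained trans-hydrindane with five stereocentres around ring A, three differently substituted oxygens, and a trisubstituted exocyclic alkene of fixed geometry beside a ring-fusion centre. The strategy rests on one feature: C1, C2, C3, C3a, C7a with C8 and C9 are a 2-methylcyclohex-2-enone from which C8 has been pushed out of the ring, and C4, C10 and C5 are an isopropenyl group on C3a. That is the carbon skeleton of carvone, and the remaining five carbons (C6, C7, isopropyl) are one branched unit. The Z geometry puts hydrogen, not methyl, next to C7a and the isopropyl group, so it should also be the thermodynamically preferred isomer.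

## Retrosynthetic reasoning

**Protecting group and esters (22 ⇒ 21 ⇒ 20 ⇒ 19).** The C6 hydroxyl is freed last from silyl ether 21, because a free OH earlier would compete in every acylation. The C2 acetate is cut at its acyl C–O bond to alcohol 20, and the C2–H bond is traced to ketone 19. The two faces of that carbonyl are nearly equivalent in a trans-hydrindane, so the forward reduction has to be reagent-controlled.

**Ethylidene (19 ⇒ 17 ⇒ 16).** The C1=C8 alkene is traced to an acetyl group on C1. In β-diketone 16 the ring oxygen is fixed as an enol ether (17), the acetyl carbonyl is reduced, and acid moves the unsaturation out to C8 while restoring the C2 ketone. This avoids any olefination of a hindered ketone and lets strain decide the geometry.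

**Key disconnection (16 ⇒ 14).** The C1–C2 bond is cut and C2 is re-attached to C8, which expands ring B to the six-membered epoxy ketone 14. Forward, a Lewis acid opens the epoxide at C1 and the acyl carbon C2 shifts from C8 to C1. The cut is made here because the decalin is far easier to build than the hydrindane, and because the rearrangement leaves exactly the acetyl and ketone groups the end game needs.

**Ring A oxygens (14 ⇒ 12 + 13 ⇒ 11 ⇒ 10 ⇒ 9).** The enoate is removed at its ester bond to alcohol 12 and acid 13; it is put on early so that no late differentiation of two hydroxyls is needed. The C5–O bond is traced to allylic hydroxylation of the methylidene in 11, the epoxide to nucleophilic epoxidation of enone 10, and the silyl ether to alcohol 9. Silylating C6 first blocks the α face for the C5 oxidation.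

**Ring A closure (9 ⇒ 8).** The C5–C6 bond is cut to give keto aldehyde 8. Forward, a carbonyl-ene reaction between the aldehyde and the isopropenyl group closes the ring, forms the methylidene and places the C6 hydroxyl axial in one step.

**C7a–C7 bond (8 ⇒ 7 ⇒ 6 + 4).** The aldehyde comes from nitro compound 7 by a Nef reaction. The C7a–C7 bond is cut to silyloxydiene 6 and nitroalkene 4; forward, the γ-carbon of the dienol ether adds to the nitroalkene anti to the isopropenyl group, which sets C7a and C7.

**Starting materials (6 ⇒ 5; 4 ⇒ 3 ⇒ 1 + 2).** Diene 6 is the linearly conjugated silyl dienol ether of (S)-carvone 5, whose stereocentre becomes C3a. Nitroalkene 4 comes from 2-methylpropanal 1 and nitromethane 2 by nitroaldol addition and dehydration.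

## Alternatives that were turned down

**Alternative 1:** Ring A is opened at C4–C5. Forward, silyl enol ether A1 (a trans-2,3-disubstituted cyclopentane with a vinyl group on C3a) would be treated with Pd(OAc)2 under oxygen in DMSO. The enol ether carbon adds to the palladium-bound vinyl group and β-hydride elimination gives ketone A2 with the C4 methylidene in place.
- For: neutral, catalytic in divalent palladium, ring and methylidene in one step. The C6 ketone allows C7 to be corrected by equilibration and activates C5; on C7 this is stronger than the kinetic control the chosen route relies on in step 4.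
- Against: A1 needs three defined centres on a cyclopentane that no cheap chiral-pool compound offers. A2 is a β,γ-unsaturated ketone that tends to conjugate. A2 has a ketal on C1 and CH2 at C2, so the ethylidene would need olefination of a ketone next to C7a without geometric control, and the C2 oxygen an allylic oxidation beside a second reactive alkene.
- Comparison: the chosen strategy takes C3a, the C2 oxygen and the C8–C9 unit ready-made from carvone and lets strain fix the alkene geometry; it should also be shorter.

**Alternative 2:** Ring B is cut at C1–C2 together with the C8–C9 bond. Forward, Ni(cod)2 with Me2Zn couples the aldehyde of ynal A3 to the ethynyl group on C7a and adds methyl to the alkyne terminus on the same side, giving allylic alcohol A4.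
- For: one step makes the five-membered ring, the C2 carbinol and the Z-ethylidene, which takes steps 12 to 14 in the chosen route. The geometry follows from the syn addition, not from thermodynamics, so on ring B this alternative is stronger.
- Against: the C2 configuration depends on substrate control through a flexible tether. A3 has three contiguous stereocentres that must come from asymmetric synthesis. In A4 both C5 and C6 are CH2 and C6 is not activated by the masked C4 carbonyl, so the trans-diaxial oxygen pair would need a long late sequence.
- Comparison: the chosen route sets the C6 hydroxyl in the ring-forming step and the C5 oxygen by one allylic oxidation, both before the ring contraction.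

**Alternative 3:** Ring A is cut at C5–C6 on a hydrindane. Forward, Me2AlCl would activate the aldehyde of keto aldehyde A5, which bonds to the CH2 terminus of the isopropenyl group on C3a while a methyl hydrogen passes to oxygen, giving ketone A6 with the methylidene and the axial C6 alcohol.
- For: this is the same ene reaction as step 6 of the chosen route, so it is equally good for C4 and C6. It needs no skeletal rearrangement and so avoids the riskiest step of the chosen route.
- Against: A5 is a trans-2,3-disubstituted cyclopentanone that carvone cannot supply, with two adjacent epimerisable centres (C7a next to the ketone, C7 next to the aldehyde). A6 has its carbonyl on C1 and CH2 at C2, so the ethylidene again needs a geometry-uncontrolled olefination and the C2 oxygen a later oxidation.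
- Comparison: the chosen strategy accepts the rearrangement risk in exchange for a chiral-pool six-membered precursor that already holds the C2 oxygen and C8–C9.

Key step: step 11

## Route

Step 1
Reactants: 1 2-methylpropanal; 2 nitromethane
Product: 3 3-methyl-1-nitrobutan-2-ol (racemic)
Conditions: MeNO2 (3 equiv), NaOH (10 mol%), EtOH/H2O, 0 °C → rt
Reagents that add atoms: none
Why: Henry (nitroaldol) reaction of an unhindered aldehyde; the carbinol centre is removed in the next step, so its configuration does not matter.

Step 2
Reactants: 3 3-methyl-1-nitrobutan-2-ol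
Product: 4 (E)-3-methyl-1-nitrobut-1-ene
Conditions: MsCl, Et3N, CH2Cl2, 0 °C
Reagents that add atoms: none
Why: Mesylation and E1cB elimination of a β-nitro alcohol; the conjugated nitroalkene should form as the more stable E isomer.

Step 3
Reactants: 5 (S)-carvone
Product: 6 (5R)-2-methyl-5-(prop-1-en-2-yl)-1-(trimethylsilyloxy)cyclohexa-1,3-diene
Conditions: MeMgBr (1.2 equiv), FeCl3 (3 mol%), Et2O, −20 °C; then Me3SiCl, Et3N, HMPA, −20 °C → rt
Reagents that add atoms: chlorotrimethylsilane, C[Si](C)(C)Cl
Why: Iron-catalysed deprotonation by the Grignard reagent under equilibrating conditions should remove the γ-hydrogen (at the future C7a) and give the linearly conjugated, thermodynamic dienolate instead of the kinetic cross-conjugated one; O-silylation fixes it and C3a is untouched.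

Step 4
Reactants: 6 silyloxydiene; 4 (E)-3-methyl-1-nitrobut-1-ene
Product: 7 (4R,5R)-2-methyl-4-[(2S)-3-methyl-1-nitrobutan-2-yl]-5-(prop-1-en-2-yl)cyclohex-2-en-1-one
Conditions: SnCl4 (1.1 equiv), CH2Cl2, −78 °C; then aq. NaHCO3
Reagents that add atoms: none
Why: Vinylogous Mukaiyama–Michael addition: the γ-terminus (C7a) attacks the nitroalkene β-carbon because the α-position C8 is blocked by its methyl group, and it does so anti to the isopropenyl group, which sets the trans C3a/C7a relationship. C7 is set by the compact approach with the nitro group over the diene and the isopropyl group pointing away, the same topology as the endo-nitro [4+2] addition.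

Step 5
Reactants: 7 nitro enone
Product: 8 (2S)-3-methyl-2-[(1R,6R)-3-methyl-4-oxo-6-(prop-1-en-2-yl)cyclohex-2-en-1-yl]butanal
Conditions: NaOMe (1.05 equiv), MeOH, 0 °C; then TiCl3 (4 equiv, aq.), NH4OAc buffer (pH ≈ 5), THF, 0 °C → rt
Reagents that add atoms: water, O
Why: Reductive Nef reaction: trivalent titanium reduces the nitronate to the imine, which hydrolyses to the aldehyde near neutral pH, so the isopropenyl group, the enone and the epimerisable C7 centre next to the new aldehyde should survive.

Step 6
Reactants: 8 keto aldehyde
Product: 9 trans-decalin enone alcohol (C2 ketone, C8=C1 alkene, 8-methyl, 4-methylidene, 6α-OH axial, 7α-isopropyl equatorial; H-3a β, H-7a α)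
Conditions: Me2AlCl (2.5 equiv), CH2Cl2, −78 → −20 °C; then 1 M HCl
Reagents that add atoms: none
Why: Type-2 intramolecular carbonyl-ene reaction: the aluminium-bound aldehyde carbon C6 bonds to the CH2 terminus of the isopropenyl group (C5) while a hydrogen of its methyl group passes to oxygen, closing ring A as a chair with trans fusion and equatorial isopropyl. The carbonyl oxygen must be axial to reach that hydrogen, which gives the axial 6α-alcohol and the C4 methylidene.

Step 7
Reactants: 9 decalin enone alcohol
Product: 10 6α-TBS ether of 9
Conditions: tBuMe2SiOTf, 2,6-lutidine, CH2Cl2, −78 → 0 °C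
Reagents that add atoms: tert-butyldimethylsilyl trifluoromethanesulfonate, CC(C)(C)[Si](C)(C)OS(=O)(=O)C(F)(F)F
Why: The hindered axial alcohol needs the silyl triflate; the weak base leaves the enone alone, and the bulky axial ether later shields the α face of C5.

Step 8
Reactants: 10 decalin enone silyl ether
Product: 11 1β,8β-epoxy decalin-2-one (6α-OTBS, 4-methylidene, 7α-isopropyl)
Conditions: 30% H2O2, NaOH (0.3 equiv), MeOH, 0 °C
Reagents that add atoms: hydrogen peroxide, OO
Why: Weitz–Scheffer epoxidation: hydroperoxide adds only to the enone, axially at C1 on the β face as with carvone itself, and the enolate closes the cis epoxide on that face; the isolated methylidene is inert.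

Step 9
Reactants: 11 epoxy ketone
Product: 12 5β-hydroxy epoxy ketone (5β-OH axial, trans to 6α-OTBS)
Conditions: SeO2 (0.5 equiv), tBuOOH (3 equiv), CH2Cl2, rt
Reagents that add atoms: tert-butyl hydroperoxide, CC(C)(C)OO (the oxygen is passed on by SeO2, O=[Se]=O)
Why: Allylic hydroxylation by ene reaction and [2,3]-sigmatropic shift at the ring CH2 (C5) of the 1,1-disubstituted alkene, which is preferred over the ring-fusion CH at C3a. Oxygen should arrive axially on the β face, anti to the axial silyloxy group on C6, giving the trans-diaxial pair.

Step 10
Reactants: 12 5β-hydroxy epoxy ketone; 13 (E)-3-methylpent-2-enoic acid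
Product: 14 5β-enoate of 12 (epoxy ketone precursor of the key step)
Conditions: N,N'-dicyclohexylcarbodiimide (DCC), 4-(dimethylamino)pyridine (0.2 equiv), CH2Cl2, 0 °C → rt
Reagents that add atoms: none
Why: Steglich esterification of the only free hydroxyl; the nearly neutral activation should keep the β,β-disubstituted enoate conjugated and E.

Step 11
Reactants: 14 epoxy ketone ester
Product: 16 1α-acetyl-trans-hydrindan-2-one (β-diketone; 5β-enoate; 6α-OTBS; 7α-isopropyl; 4-methylidene), via 1β-acetyl epimer 15 (not isolated)
Conditions: BF3·OEt2 (2.5 equiv), CH2Cl2, −40 → 0 °C; aq. NaHCO3; then Et3N (cat.), CH2Cl2, rt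
Reagents that add atoms: none
Why: BF3 binds the epoxide oxygen and the C1–O bond, the one remote from the electron-poor carbonyl carbon, lengthens; as it breaks, the acyl carbon C2 moves from C8 to C1 on the face opposite the departing oxygen, and the oxygen left on C8 becomes the acetyl carbonyl. This is the known Lewis-acid rearrangement of α,β-epoxy ketones to β-dicarbonyl compounds by 1,2-acyl shift, which contracts 2,3-epoxycyclohexanones to 2-acylcyclopentanones. The five-membered ring is closed by this 1,2-shift and not by a cyclisation: the C2–C8 ring bond is exchanged for C1–C2 and C8 leaves the ring, so the trans fusion at C3a/C7a is carried over unchanged. The new stereocentre C1 forms with inversion (kinetic 1β-acetyl epimer 15); lying between two carbonyl groups it should equilibrate through the enol to 16, where the acetyl group is trans to C7, and its configuration is lost later in any case. The step needs acyl migration in preference to a methyl shift from C8 (which would give a 1,2-diketone), a hydride shift from C7a, or capture of the C1 cation by fluoride. The high migratory aptitude of acyl in a concerted bridged transition state and the secondary nature of C1, which rules out a free cation, should secure this; neither the silyl ether nor the hindered ester places a nucleophile near C1.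

Step 12
Reactants: 16 β-diketone
Product: 17 1-acetyl-2-methoxy-hydrind-1-ene (vinylogous ester, C1=C2 in the ring; 5β-enoate; 6α-OTBS)
Conditions: HC(OMe)3, MeOH, pyridinium p-toluenesulfonate (5 mol%), rt
Reagents that add atoms: trimethyl orthoformate, COC(OC)OC
Why: Acid-catalysed, reversible enol ether formation from a β-diketone should give the more stable vinylogous ester, with the alkene inside the ring and methoxy on C2, because an exocyclic tetrasubstituted alkene at C1 would press a non-hydrogen group against C7 and its isopropyl group. The C1 stereocentre disappears and C2 stays marked for return to the ketone.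

Step 13
Reactants: 17 vinylogous ester
Product: 19 (Z)-1-ethylidene-trans-hydrindan-2-one (5β-enoate; 6α-OTBS; 7α-isopropyl; 4-methylidene), via carbinol 18 (not isolated)
Conditions: NaBH4, CeCl3·7H2O, MeOH, −20 °C; then 1 M HCl, THF, 0 °C
Reagents that add atoms: water, O
Why: Stork–Danheiser-type reductive transposition: Luche 1,2-reduction of the acetyl carbonyl leaves the esters alone, then acid ionises the allylic carbinol with help from the enol ether, and water hydrolyses the oxocarbenium ion to the C2 ketone, leaving the C1=C8 alkene. The Z geometry (methyl towards C2, hydrogen towards C7a) is the one free of allylic strain with C7 and its isopropyl group, so it should be both the kinetic and the thermodynamic product.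

Step 14
Reactants: 19 Z-enone
Product: 20 2β-allylic alcohol (2R; 5β-enoate; 6α-OTBS)
Conditions: (S)-Me-CBS oxazaborolidine [(S)-1-methyl-3,3-diphenyltetrahydro-1H,3H-pyrrolo[1,2-c][1,3,2]oxazaborole] (0.5 equiv), catecholborane (2 equiv), toluene, −78 °C; then MeOH
Reagents that add atoms: none
Why: Corey–Bakshi–Shibata reduction: the two faces of the C2 carbonyl are almost equivalent in a trans-hydrindane, so the catalyst decides. With the alkylidene carbon C1 as the large group, the (S)-catalyst should deliver hydride to the α face and give the 2β (2R) alcohol; catecholborane at −78 °C should not touch the alkenes or esters.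

Step 15
Reactants: 20 2β-allylic alcohol
Product: 21 2β-acetate (5β-enoate; 6α-OTBS)
Conditions: Ac2O, pyridine, 4-(dimethylamino)pyridine (cat.), CH2Cl2, 0 °C → rt
Reagents that add atoms: acetic anhydride, CC(=O)OC(C)=O
Why: Standard acylation of the only free hydroxyl, with retention at C2.

Step 16
Reactants: 21 silyl ether diester
Product: 22 target, (1Z,2R,3aR,5S,6S,7S,7aR)-2-acetoxy-1-ethylidene-6-hydroxy-4-methylidene-7-(propan-2-yl)octahydro-1H-inden-5-yl (E)-3-methylpent-2-enoate
Conditions: HF·pyridine, pyridine, THF, 0 °C → rt
Reagents that add atoms: none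
Why: Fluoride cleavage of the silyl ether under buffered conditions that should spare both esters; the trans-diaxial arrangement of the C5 ester and the freed C6 hydroxyl blocks acyl migration.

## Compound list

1 | 2-methylpropanal | CC(C)C=O | starting material
2 | nitromethane | C[N+](=O)[O-] | starting material
3 | 3-methyl-1-nitrobutan-2-ol (racemic) | CC(C)C(O)C[N+](=O)[O-] | intermediate
4 | (E)-3-methyl-1-nitrobut-1-ene | CC(C)/C=C/[N+](=O)[O-] | intermediate
5 | (S)-carvone | C=C(C)[C@@H]1CC(=O)C(C)=CC1 | starting material
6 | (5R)-2-methyl-5-(prop-1-en-2-yl)-1-(trimethylsilyloxy)cyclohexa-1,3-diene | C=C(C)[C@@H]1CC(O[Si](C)(C)C)=C(C)C=C1 | intermediate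
7 | (4R,5R)-2-methyl-4-[(2S)-3-methyl-1-nitrobutan-2-yl]-5-(prop-1-en-2-yl)cyclohex-2-en-1-one | C=C(C)[C@@H]1CC(=O)C(C)=C[C@H]1[C@H](C(C)C)C[N+](=O)[O-] | intermediate
8 | (2S)-3-methyl-2-[(1R,6R)-3-methyl-4-oxo-6-(prop-1-en-2-yl)cyclohex-2-en-1-yl]butanal | C=C(C)[C@@H]1CC(=O)C(C)=C[C@H]1[C@H](C(C)C)C=O | intermediate
9 | trans-decalin enone alcohol (C2 ketone, C8=C1, 8-methyl, 4-methylidene, 6α-OH, 7α-isopropyl) | C=C1[C@@H]2CC(=O)C(C)=C[C@H]2[C@H](C(C)C)[C@H](O)C1 | intermediate
10 | 6α-TBS ether of 9 | C=C1[C@@H]2CC(=O)C(C)=C[C@H]2[C@H](C(C)C)[C@H](O[Si](C)(C)C(C)(C)C)C1 | intermediate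
11 | 1β,8β-epoxy decalin-2-one (6α-OTBS) | C=C1[C@@H]2CC(=O)[C@@]3(C)O[C@H]3[C@H]2[C@H](C(C)C)[C@H](O[Si](C)(C)C(C)(C)C)C1 | intermediate
12 | 5β-hydroxy-1β,8β-epoxy decalin-2-one (6α-OTBS) | C=C1[C@@H]2CC(=O)[C@@]3(C)O[C@H]3[C@H]2[C@H](C(C)C)[C@H](O[Si](C)(C)C(C)(C)C)[C@H]1O | intermediate
13 | (E)-3-methylpent-2-enoic acid | CC/C(C)=C/C(=O)O | starting material
14 | 5β-[(E)-3-methylpent-2-enoyloxy]-1β,8β-epoxy decalin-2-one (6α-OTBS), key-step precursor | C=C1[C@@H]2CC(=O)[C@@]3(C)O[C@H]3[C@H]2[C@H](C(C)C)[C@H](O[Si](C)(C)C(C)(C)C)[C@H]1OC(=O)/C=C(\C)CC | intermediate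
15 | 1β-acetyl-trans-hydrindan-2-one, kinetic epimer (not isolated) | C=C1[C@@H]2CC(=O)[C@@H](C(C)=O)[C@H]2[C@H](C(C)C)[C@H](O[Si](C)(C)C(C)(C)C)[C@H]1OC(=O)/C=C(\C)CC | intermediate
16 | 1α-acetyl-trans-hydrindan-2-one (5β-enoate, 6α-OTBS), key-step product | C=C1[C@@H]2CC(=O)[C@H](C(C)=O)[C@H]2[C@H](C(C)C)[C@H](O[Si](C)(C)C(C)(C)C)[C@H]1OC(=O)/C=C(\C)CC | intermediate
17 | 1-acetyl-2-methoxy-hydrind-1-ene vinylogous ester | C=C1[C@@H]2CC(OC)=C(C(C)=O)[C@H]2[C@H](C(C)C)[C@H](O[Si](C)(C)C(C)(C)C)[C@H]1OC(=O)/C=C(\C)CC | intermediate
18 | 1-(1-hydroxyethyl)-2-methoxy-hydrind-1-ene (carbinol epimers at C8, not isolated) | C=C1[C@@H]2CC(OC)=C(C(C)O)[C@H]2[C@H](C(C)C)[C@H](O[Si](C)(C)C(C)(C)C)[C@H]1OC(=O)/C=C(\C)CC | intermediate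
19 | (Z)-1-ethylidene-trans-hydrindan-2-one (5β-enoate, 6α-OTBS) | C=C1[C@@H]2CC(=O)/C(=C\C)[C@H]2[C@H](C(C)C)[C@H](O[Si](C)(C)C(C)(C)C)[C@H]1OC(=O)/C=C(\C)CC | intermediate
20 | 2β-hydroxy-(Z)-1-ethylidene hydrindane (5β-enoate, 6α-OTBS) | C=C1[C@@H]2C[C@@H](O)/C(=C\C)[C@H]2[C@H](C(C)C)[C@H](O[Si](C)(C)C(C)(C)C)[C@H]1OC(=O)/C=C(\C)CC | intermediate
21 | 2β-acetoxy-(Z)-1-ethylidene hydrindane (5β-enoate, 6α-OTBS) | C=C1[C@@H]2C[C@@H](OC(C)=O)/C(=C\C)[C@H]2[C@H](C(C)C)[C@H](O[Si](C)(C)C(C)(C)C)[C@H]1OC(=O)/C=C(\C)CC | intermediate
22 | CNP0418642.2 | C=C1[C@@H]2C[C@@H](OC(C)=O)/C(=C\C)[C@H]2[C@H](C(C)C)[C@H](O)[C@H]1OC(=O)/C=C(\C)CC | target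

## Step count and least certain steps

Total: 16 steps. Longest linear sequence: 15 steps (steps 1, 2, 4–16 from 2-methylpropanal); 14 steps from (S)-carvone.

**Step 11 (key step).** The most likely failure is diversion of the developing positive charge at C1 by a 1,2-hydride shift from C7a, whose axial C–H bond lies antiperiplanar to the breaking C1–O bond of the β-epoxide; this would lead to elimination at the ring fusion instead of ring contraction. The fallback uses the epoxide of opposite configuration, in which that C–H bond is synclinal to the C1–O bond. It sets out from 10. Luche reduction (NaBH4, CeCl3·7H2O, MeOH, −40 °C) by axial hydride attack should give the 2α-allylic alcohol F1. Hydroxyl-directed epoxidation (VO(acac)2, tBuOOH, CH2Cl2, 0 °C) should epoxidise only the allylic alkene, syn to the hydroxyl, giving the 2α-hydroxy-1α,8α-epoxide F2. Oxidation with the triacetoxy periodinane (DMP, NaHCO3, CH2Cl2) would give the 1α,8α-epoxy ketone F3. Allylic hydroxylation as in step 9 would give the 5β-hydroxy-1α,8α-epoxy ketone F4, and Steglich esterification with 13 the 5β-enoate α-epoxide F5. BF3·OEt2 would then shift the acyl carbon with inversion to give the 1α-acetyl diketone directly, so the fallback returns to the route at 16.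

**Step 4.** The likely problems are poor discrimination between the two faces of the nitroalkene in an open transition state, giving C7 epimers, and sluggish bond formation between two branched carbons with Lewis-acid damage to the diene. The fallback replaces the open addition by a closed cycloaddition. It sets out from 6 and 4: heating in toluene (80 °C, radical inhibitor) should give, through the endo-nitro Diels–Alder transition state on the face anti to the isopropenyl group, the bicyclo[2.2.2]octene silyl ether F6. Desilylation (Bu4NF, AcOH, THF, 0 °C) would trigger retro-Henry fragmentation of the bridgehead β-nitro alkoxide and return to the route at 7.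

**Step 12.** The risk is enol ether formation on the acetyl oxygen, or a mixture of both regioisomers; the exocyclic isomer would lose the C2 oxygen in step 13. The fallback turns that regiochemistry to use with a different enol derivative. It sets out from 16: KN(SiMe3)2 with 18-crown-6 and PhNTf2 (THF, −78 °C) should give, under non-chelating conditions, the exocyclic enol triflate F7 with the triflate on the C7a side. Hydrogenolysis with retention (Pd(OAc)2, PPh3, HCO2H, Bu3N, DMF, 60 °C) would replace the triflate by hydrogen and return to the route at 19.

**Step 9.** Oxygen may be delivered to the equatorial α side of C5, or the allylic alcohol may be oxidised further to the C5 ketone if the reaction is pushed. The fallback corrects the configuration during esterification. It sets out from 11: if the oxidation gives the 5α-hydroxy epimer F8, Mitsunobu esterification with 13 (PPh3, diisopropyl azodicarboxylate, toluene, 0 °C) should install the enoate with inversion and return to the route at 14.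

**Step 14.** Facial control may be insufficient if the alkylidene side does not act as the large group or if the weak substrate bias opposes the catalyst, giving both C2 epimers. The fallback accepts a mixture and inverts the wrong epimer. It sets out from 19: Luche reduction (NaBH4, CeCl3·7H2O, MeOH, −40 °C) and separation would give 20 and the 2α-alcohol F9. Mitsunobu reaction of the latter with acetic acid (PPh3, diisopropyl azodicarboxylate, THF, 0 °C) should give the acetate with inversion and return to the route at 21, while 20 is acetylated as in step 15.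

**Step 3.** Enolisation may occur at the α′-position (C3) to give the cross-conjugated dienol ether, or the Grignard reagent may add to the enone. The fallback reaches the linear dienolate through the enol acetate. It sets out from 5: isopropenyl acetate with TsOH (cat.) at reflux should give, under thermodynamic control, the linear dienol acetate F10. Cleavage with MeLi (2 equiv, THF, 0 °C) and silylation of the lithium dienolate with Me3SiCl would return to the route at 6.

## Further compounds

F1 | step 11 | 2α-hydroxy decalin allylic alcohol (C8=C1, 6α-OTBS) | C=C1[C@@H]2C[C@H](O)C(C)=C[C@H]2[C@H](C(C)C)[C@H](O[Si](C)(C)C(C)(C)C)C1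
F2 | step 11 | 2α-hydroxy-1α,8α-epoxy decalin (6α-OTBS) | C=C1[C@@H]2C[C@H](O)[C@]3(C)O[C@@H]3[C@H]2[C@H](C(C)C)[C@H](O[Si](C)(C)C(C)(C)C)C1
F3 | step 11 | 1α,8α-epoxy decalin-2-one (6α-OTBS) | C=C1[C@@H]2CC(=O)[C@]3(C)O[C@@H]3[C@H]2[C@H](C(C)C)[C@H](O[Si](C)(C)C(C)(C)C)C1
F4 | step 11 | 5β-hydroxy-1α,8α-epoxy decalin-2-one (6α-OTBS) | C=C1[C@@H]2CC(=O)[C@]3(C)O[C@@H]3[C@H]2[C@H](C(C)C)[C@H](O[Si](C)(C)C(C)(C)C)[C@H]1O
F5 | step 11 | 5β-[(E)-3-methylpent-2-enoyloxy]-1α,8α-epoxy decalin-2-one (6α-OTBS) | C=C1[C@@H]2CC(=O)[C@]3(C)O[C@@H]3[C@H]2[C@H](C(C)C)[C@H](O[Si](C)(C)C(C)(C)C)[C@H]1OC(=O)/C=C(\C)CC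
F6 | step 4 | trimethyl{[2-methyl-6-nitro-5-(propan-2-yl)-8-(prop-1-en-2-yl)bicyclo[2.2.2]oct-2-en-1-yl]oxy}silane (nitro endo, isopropyl exo) | C=C(C)[C@@H]1C[C@]2(O[Si](C)(C)C)C(C)=C[C@H]1[C@H](C(C)C)[C@H]2[N+](=O)[O-]
F7 | step 12 | exocyclic enol triflate of 16 (triflate on the C7a side, methyl towards C2) | C=C1[C@@H]2CC(=O)/C(=C(\C)OS(=O)(=O)C(F)(F)F)[C@H]2[C@H](C(C)C)[C@H](O[Si](C)(C)C(C)(C)C)[C@H]1OC(=O)/C=C(\C)CC
F8 | step 9 | 5α-hydroxy epimer of 12 | C=C1[C@@H]2CC(=O)[C@@]3(C)O[C@H]3[C@H]2[C@H](C(C)C)[C@H](O[Si](C)(C)C(C)(C)C)[C@@H]1O
F9 | step 14 | 2α-hydroxy epimer of 20 | C=C1[C@@H]2C[C@H](O)/C(=C\C)[C@H]2[C@H](C(C)C)[C@H](O[Si](C)(C)C(C)(C)C)[C@H]1OC(=O)/C=C(\C)CC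
F10 | step 3 | (5R)-2-methyl-5-(prop-1-en-2-yl)cyclohexa-1,3-dien-1-yl acetate | C=C(C)[C@@H]1CC(OC(C)=O)=C(C)C=C1
A1 | alternative 1 | trimethyl({4-methyl-3-[7-vinyl-1,4-dioxaspiro[4.4]nonan-6-yl]pent-1-en-2-yl}oxy)silane (trans-6,7) | C=C[C@@H]1CCC2(OCCO2)[C@H]1[C@H](C(C)C)C(=C)O[Si](C)(C)C
A2 | alternative 1 | trans-hydrindane with C1 dioxolane ketal, C4 methylidene, C6 ketone and 7-isopropyl | C=C1[C@@H]2CCC3(OCCO3)[C@H]2[C@H](C(C)C)C(=O)C1
A3 | alternative 2 | 2-[7-ethynyl-8-(propan-2-yl)-1,4-dioxaspiro[4.5]decan-6-yl]acetaldehyde (trans-6,7) | C12(OCCO1)[C@H](CC=O)[C@@H](C#C)[C@H](C(C)C)CC2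
A4 | alternative 2 | trans-hydrindane allylic alcohol with C4 dioxolane ketal, 2β-OH, Z-ethylidene and 7-isopropyl | C12(OCCO1)[C@@H]3C[C@@H](O)/C(=C\C)[C@H]3[C@H](C(C)C)CC2
A5 | alternative 3 | 3-methyl-2-[2-oxo-5-(prop-1-en-2-yl)cyclopentyl]butanal (trans) | C=C(C)[C@@H]1CCC(=O)[C@H]1[C@H](C(C)C)C=O
A6 | alternative 3 | trans-hydrindan-1-one with C4 methylidene, axial 6α-OH and 7-isopropyl | C=C1[C@@H]2CCC(=O)[C@H]2[C@H](C(C)C)[C@H](O)C1
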